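**Assumption:** the target has no stereocentre and no E/Z-stereogenic double bond (both prenyl olefins end in CMe2), so it is made as the one achiral compound; the racemic early intermediates lose their stereocentres on aromatisation.

## Retrosynthetic overview

1. Target 12 ⇐ 3,5-diallyl resorcylate 11 by double olefin cross-metathesis with 2-methylbut-2-ene (allyl → prenyl).
2. 11 ⇐ bis(allyl ether) 9 by double aromatic Claisen rearrangement (C3 and C5 are the only free ring carbons) ⇐ resorcylate 8 by O-allylation.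
3. 8 ⇐ cyclohexane-1,3-dione ester 6 by bromination/dehydrobromination. The resorcylate ring is the only ring built, first as its dihydro form and then aromatised.
4. 6 ⇐ enone 3 + dimethyl malonate 4: intermolecular Michael addition (C1–C6 bond), then intramolecular Claisen (Dieckmann) closure (C2–C3 bond).
5. 3 ⇐ 3-phenylpropanal 1 + acetonyl ylide 2 (Wittig); the phenyl ring is bought in.

## Route

Step 1
Reactants: 1 3-phenylpropanal; 2 1-(triphenyl-λ5-phosphanylidene)propan-2-one
Product: 3 (E)-6-phenylhex-3-en-2-one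
Conditions: 2 (1.1 equiv), CH2Cl2, rt → 40 °C, 16 h
Reagents that add atoms: none
Why: Wittig olefination with a ketone-stabilised ylide gives the E-enone cleanly and avoids the self-aldol problems of the enolisable aldehyde under basic aldol conditions.

Step 2
Reactants: 3 (E)-6-phenylhex-3-en-2-one; 4 dimethyl malonate
Product: 6 methyl 2-hydroxy-4-oxo-6-(2-phenylethyl)cyclohex-2-ene-1-carboxylate (racemic trans; enol form of the 2,4-dione), via Michael adduct 5 (not isolated)
Conditions: NaOMe (1.2 equiv), MeOH, rt then reflux 4 h; then cold aq. HCl to pH 3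
Reagents that add atoms: none
Why: Sodiomalonate adds 1,4 to the enone (Michael addition) and the methyl-ketone enolate then closes onto a malonate ester (Claisen/Dieckmann condensation), driven by the stabilised 1,3-dione enolate; the two new stereocentres (racemic, trans by equilibration) are erased in step 3.

Step 3
Reactants: 6 methyl 2-hydroxy-4-oxo-6-(2-phenylethyl)cyclohex-2-ene-1-carboxylate
Product: 8 methyl 2,4-dihydroxy-6-(2-phenylethyl)benzoate, via bromo-dione 7 (not isolated)
Conditions: Br2 (1.0 equiv), DMF, 0 °C → rt 1 h, then 80 °C 12 h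
Reagents that add atoms: none
Why: Electrophilic bromination at the enolic C3 followed by thermal loss of HBr and tautomerisation is an oxidative aromatisation of the dihydroresorcylate; 80 °C is below the decarboxylation range, so the ester is kept.

Step 4
Reactants: 8 methyl 2,4-dihydroxy-6-(2-phenylethyl)benzoate
Product: 9 methyl 6-(2-phenylethyl)-2,4-bis(prop-2-en-1-yloxy)benzoate
Conditions: allyl bromide (3 equiv), K2CO3 (4 equiv), DMF, 60 °C, 12 h
Reagents that add atoms: allyl bromide, C=CCBr
Why: Williamson ether synthesis in a polar aprotic solvent gives O-allylation of both phenoxides; heating and excess halide are needed for the hydrogen-bonded 2-OH.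

Step 5
Reactants: 9 methyl 6-(2-phenylethyl)-2,4-bis(prop-2-en-1-yloxy)benzoate
Product: 11 methyl 2,4-dihydroxy-6-(2-phenylethyl)-3,5-di(prop-2-en-1-yl)benzoate, via mono-Claisen phenol 10 (not isolated)
Conditions: N,N-diethylaniline, 200 °C, Ar, sealed tube, 10 h
Reagents that add atoms: none
Why: Two successive aromatic Claisen rearrangements converge on the 3,5-diallyl compound because C3 and C5 are the only open ring carbons: an allyl group that reaches an occupied ortho carbon is relayed by Cope shift to the free para carbon, and rearomatisation to the chelated phenol makes each shift irreversible.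

Step 6
Reactants: 11 methyl 2,4-dihydroxy-6-(2-phenylethyl)-3,5-di(prop-2-en-1-yl)benzoate
Product: 12 methyl 2,4-dihydroxy-3,5-bis(3-methylbut-2-en-1-yl)-6-(2-phenylethyl)benzoate
Conditions: Grubbs II (2 × 5 mol %), 2-methylbut-2-ene/CH2Cl2 1:1, 40 °C, sealed tube, 24 h
Reagents that add atoms: 2-methylbut-2-ene, CC=C(C)C
Why: Olefin cross-metathesis of each terminal allyl group with excess 2-methylbut-2-ene installs the isopropylidene terminus with loss of propene; the trisubstituted prenyl olefin does not re-enter metathesis, and the free phenols and ester are tolerated.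

## Compound list

1 | 3-phenylpropanal | O=CCCc1ccccc1 | starting material
2 | 1-(triphenyl-λ5-phosphanylidene)propan-2-one | CC(=O)C=P(c1ccccc1)(c1ccccc1)c1ccccc1 | starting material
3 | (E)-6-phenylhex-3-en-2-one | CC(=O)/C=C/CCc1ccccc1 | intermediate
4 | dimethyl malonate | COC(=O)CC(=O)OC | starting material
5 | dimethyl 2-(5-oxo-1-phenylhexan-3-yl)propanedioate (racemic, one stereocentre; not isolated) | COC(=O)C(C(=O)OC)C(CCc1ccccc1)CC(C)=O | intermediate
6 | methyl 2-hydroxy-4-oxo-6-(2-phenylethyl)cyclohex-2-ene-1-carboxylate (racemic, trans C1/C6, one enantiomer drawn; enol tautomer of the 2,4-dione) | COC(=O)[C@@H]1[C@@H](CCc2ccccc2)CC(=O)C=C1O | intermediate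
7 | methyl 3-bromo-2-hydroxy-4-oxo-6-(2-phenylethyl)cyclohex-2-ene-1-carboxylate (racemic, trans, one enantiomer drawn; not isolated) | COC(=O)[C@@H]1[C@@H](CCc2ccccc2)CC(=O)C(Br)=C1O | intermediate
8 | methyl 2,4-dihydroxy-6-(2-phenylethyl)benzoate | COC(=O)c1c(O)cc(O)cc1CCc1ccccc1 | intermediate
9 | methyl 6-(2-phenylethyl)-2,4-bis(prop-2-en-1-yloxy)benzoate | COC(=O)c1c(OCC=C)cc(OCC=C)cc1CCc1ccccc1 | intermediate
10 | methyl 2-hydroxy-6-(2-phenylethyl)-3-(prop-2-en-1-yl)-4-(prop-2-en-1-yloxy)benzoate (not isolated) | COC(=O)c1c(O)c(CC=C)c(OCC=C)cc1CCc1ccccc1 | intermediate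
11 | methyl 2,4-dihydroxy-6-(2-phenylethyl)-3,5-di(prop-2-en-1-yl)benzoate | COC(=O)c1c(O)c(CC=C)c(O)c(CC=C)c1CCc1ccccc1 | intermediate
12 | methyl 2,4-dihydroxy-3,5-bis(3-methylbut-2-en-1-yl)-6-(2-phenylethyl)benzoate (achiral) | COC(=O)c1c(O)c(CC=C(C)C)c(O)c(CC=C(C)C)c1CCc1ccccc1 | target

## Step count

Total step count: 6. Longest linear sequence: 6 (1 → 3 → 6 → 8 → 9 → 11 → 12).

## Steps most likely to fail, with fallbacks

**Step 3 (oxidative aromatisation).** With one equivalent of bromine the reaction can stall or over-brominate the electron-rich resorcylate. The fallback sets out from 6 and comes back at 8. Compound 6 is treated with Br2 (3.05 equiv) in AcOH at rt, so that oxidation and exhaustive ring bromination run to one product, methyl 3,5-dibromo-2,4-dihydroxy-6-(2-phenylethyl)benzoate F1. Both bromines are then removed by hydrogenolysis (H2 1 atm, 10 % Pd/C, NaOAc, MeOH, rt) to give 8.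

**Step 5 (double Claisen).** The high temperature may give incomplete second migration or dihydrobenzofuran by-products. The fallback sets out from 8 and comes back at 11, replacing steps 4 and 5 by halogenation and cross-coupling. Compound 8 is iodinated at both activated positions (NIS 2.1 equiv, MeCN, rt) to methyl 2,4-dihydroxy-3,5-diiodo-6-(2-phenylethyl)benzoate F2. Both phenols are protected (NaH, MOMCl, DMF, 0 °C → rt) to give methyl 3,5-diiodo-2,4-bis(methoxymethoxy)-6-(2-phenylethyl)benzoate F3. A double Stille coupling (allyltributylstannane 3 equiv, Pd(PPh3)4, CuI, CsF, DMF, 80 °C) gives methyl 2,4-bis(methoxymethoxy)-6-(2-phenylethyl)-3,5-di(prop-2-en-1-yl)benzoate F4. Acetal cleavage (HCl, MeOH, 40 °C; safe because only allyl groups, not prenyl groups, are present) returns 11.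

**Step 6 (double cross-metathesis).** Ruthenium hydride may isomerise allyl to propenyl, or conversion of the second, more hindered allyl group may be incomplete. The fallback sets out from 11 and comes back at 12, building the olefins by carbonyl olefination. Compound 11 is silylated (TBSOTf, 2,6-lutidine, CH2Cl2, 0 °C → rt) to methyl 2,4-bis[(tert-butyldimethylsilyl)oxy]-6-(2-phenylethyl)-3,5-di(prop-2-en-1-yl)benzoate F5. Lemieux–Johnson cleavage (OsO4 cat., NaIO4, 2,6-lutidine, dioxane/H2O, rt) gives methyl 2,4-bis[(tert-butyldimethylsilyl)oxy]-3,5-bis(2-oxoethyl)-6-(2-phenylethyl)benzoate F6. Wittig reaction with isopropylidenetriphenylphosphorane (from isopropyltriphenylphosphonium iodide and n-BuLi, THF, −78 → 0 °C) gives methyl 2,4-bis[(tert-butyldimethylsilyl)oxy]-3,5-bis(3-methylbut-2-en-1-yl)-6-(2-phenylethyl)benzoate F7. Desilylation (TBAF, AcOH, THF, 0 °C) gives 12 without acid that could cyclise the prenyl phenols to chromans.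

## Further compounds

F1 | step 3 | methyl 3,5-dibromo-2,4-dihydroxy-6-(2-phenylethyl)benzoate | COC(=O)c1c(O)c(Br)c(O)c(Br)c1CCc1ccccc1
F2 | step 5 | methyl 2,4-dihydroxy-3,5-diiodo-6-(2-phenylethyl)benzoate | COC(=O)c1c(O)c(I)c(O)c(I)c1CCc1ccccc1
F3 | step 5 | methyl 3,5-diiodo-2,4-bis(methoxymethoxy)-6-(2-phenylethyl)benzoate | COC(=O)c1c(OCOC)c(I)c(OCOC)c(I)c1CCc1ccccc1
F4 | step 5 | methyl 2,4-bis(methoxymethoxy)-6-(2-phenylethyl)-3,5-di(prop-2-en-1-yl)benzoate | COC(=O)c1c(OCOC)c(CC=C)c(OCOC)c(CC=C)c1CCc1ccccc1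
F5 | step 6 | methyl 2,4-bis[(tert-butyldimethylsilyl)oxy]-6-(2-phenylethyl)-3,5-di(prop-2-en-1-yl)benzoate | COC(=O)c1c(O[Si](C)(C)C(C)(C)C)c(CC=C)c(O[Si](C)(C)C(C)(C)C)c(CC=C)c1CCc1ccccc1
F6 | step 6 | methyl 2,4-bis[(tert-butyldimethylsilyl)oxy]-3,5-bis(2-oxoethyl)-6-(2-phenylethyl)benzoate | COC(=O)c1c(O[Si](C)(C)C(C)(C)C)c(CC=O)c(O[Si](C)(C)C(C)(C)C)c(CC=O)c1CCc1ccccc1
F7 | step 6 | methyl 2,4-bis[(tert-butyldimethylsilyl)oxy]-3,5-bis(3-methylbut-2-en-1-yl)-6-(2-phenylethyl)benzoate | COC(=O)c1c(O[Si](C)(C)C(C)(C)C)c(CC=C(C)C)c(O[Si](C)(C)C(C)(C)C)c(CC=C(C)C)c1CCc1ccccc1
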